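The leftover opened the meeting: at 50% conversion in the flask, the salt in the second phase has gone one for one with substrate, so a charge of 0.900 equiv leaves 0.400 per substrate charged. It is the limiting reagent.

| setting | delta | flask |
|---|---|---|
| substrate | 0.045 M | 0.091 M |
| salt in the second phase | 0.90 equiv | 0.900 equiv |
| spent carrier | 1 mol% | 1 mol% |
| added ligand | 1.2 mM | 1.2 mM |
| remark | run made earlier |  |
| volume of the second phase over the first |  | 0.25 |

delta run (percent of the substrate charged)

| time / min | product / % | substrate / % |
|---|---|---|
| 1.00 | 9.9 | 90.0 |
| 2.00 | 18.5 | 82.3 |
| 3.00 | 24.6 | 76.7 |
| 4.00 | 28.9 | 69.6 |
| 5.00 | 34.2 | 63.8 |
| 6.00 | 38.6 | 61.4 |
| 8.00 | 46.7 | 53.0 |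

(readings scatter by 1 percentage point)

- in the second phase: salt in the second phase, spent salt in the second phase; everything else is in the first
- charges count per volume of the first phase; a concentration in a rate is the amount of a species over the volume of its own phase; every rate counts per litre of the first phase
- the numbers in the tables scatter by 1 percentage point (one standard deviation)
- on the list of suspects stand: spent carrier + salt in the second phase <-> fresh carrier + spent salt in the second phase; substrate + fresh carrier -> product + spent carrier; added ligand + fresh carrier <-> idle complex
- the earlier runs hold the two phases in the same ratio of volumes as the flask asked about
- no earlier run changes the charge of salt in the second phase; that part of a forecast is a guess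

* apparent order in salt in the second phase when 50% of the substrate are converted (percent change of the rate of making product for one percent more salt in the second phase charged)
* factor on the rate of making product when 50% of the substrate are converted if salt in the second phase is charged twice over

The chair drew the round on the board: spent carrier takes up salt in the second phase and becomes fresh carrier, fresh carrier turns substrate into product and is spent again, and added ligand can hold fresh carrier as idle complex. The chair then argued that at fixed conversion extra charge goes straight onto the leftover, so one percent more charge raises the leftover by a percentage equal to charge over leftover, which comes to 2.25. This leverage is the same in the delta run, with its equal equivalents. Spent salt in the second phase stays put at fixed conversion, so the chair set the order equal to leverage times the share of the rate lost to back exchange.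

The secretary, reckoning on his own, took the fraction of substrate left in the delta run. Its logarithm fell by 0.105 min⁻¹ in the first minute, but by 0.0618 min⁻¹ between 5.00 min and 8.00 min. Read through a scatter of 1 percentage point, and taking that fall as back exchange, this gives a share of 0.413, a reading from the delta run short of 50% conversion, which he carried over to the flask unchanged. He committed to an order of 0.929 and, with 0.704 as lost rate over kept rate, a factor of 1.40.

The forecaster stood higher, at 1.1 and 1.5, arguing that “carrier doubles at the same ligand, so free ligand is lower”.

The flask gives 1.0 and 1.48.

    spent carrier + salt in the second phase ⇌ fresh carrier + spent salt in the second phase (K = 1.00, k = 5200 M⁻¹ min⁻¹)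
    substrate + fresh carrier → product + spent carrier (k = 370 M⁻¹ min⁻¹)
    added ligand + fresh carrier ⇌ idle complex (K = 660 M⁻¹, k = 2400 M⁻¹ min⁻¹)

In this flask the leverage 2.25 turns the order 1.0 into a share of the rate lost to back exchange of 0.462. The reverse step, fresh carrier with spent salt in the second phase going back to spent carrier, is the largest single effect on that order: this flask run without it drops to an order of 0.037. That run makes product 1.86 times as fast at 50% conversion.

All runs stem from a simulated flask for an exercise.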